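The constants were set for the occasion; the rest is arithmetic.

A small charge of substrate went into two vessels, and I wanted to know how the part that reacted divided itself.

    substrate → side product (k1 = 4.3 × 10⁻⁶ s⁻¹)
    substrate + target ⇌ idle adduct, settled at all times (K2 = 3.2 L mol⁻¹)
    substrate → target (k3 = 8.2 × 10⁻⁶ s⁻¹)

all flasks: substrate 3.0 M
- zeta: a single well-mixed tank run continuously and read at steady state, 15 h in it on average
- beta: a closed flask charged with all of it at once and left for 15 h; time 15 h

1. the set-up with the highest share of target in all that became target or side product, at the outlet or at the end ("none" if the first two lie within 2 percentage points) (zeta / beta / none)
2. share of target in all that became target or side product, at the outlet or at the end, zeta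
3. share of target in all that became target or side product, at the outlet or at the end, beta

- percent here means substrate units held: one idle adduct counts as two
- what is said of target includes idle adduct
- the stated concentrations are those of everything mixed, before any reaction; amounts are the same in each set-up
- in an amount of target, one idle adduct counts as one target
- run time (beta): 15 h

I went down the ladder of times from the fastest rung. The adduct balance came first, since it was kept at every moment. At the start of beta, its constant times c(substrate) was 9.6, so a free target formed then stood beside that many idle adducts. One idle adduct counts as one target, so this balance changed no count of target, and it held substrate back from both slower steps alike.

The next rung was the half-life of substrate: 23 h by the step to target alone, and 45 h by the step to side product alone. The last rung was the 15 h in each vessel, on average in zeta, which is shorter than both, so I expected substrate to remain in both.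

Then I asked what the end state must hold. Both steps are first order in the same free substrate, so the useful quantity was the selectivity factor, the target formed per side product formed, 1.91. In beta the two products pile up in that ratio, and in zeta they leave together in the same outflow, so the outlet keeps it. I reckoned 65.6 % for zeta and 65.6 % for beta, which meant no winner under the margin of 2 percentage points.

The forecast agreed, with 65.6 % for zeta, 65.6 % for beta and none as best, saying "so the vessel type changes conversion but not this share".

The simulation gave 65.6 % for zeta and 65.6 % for beta, with none as best. The vessels differed in amount: of the substrate charged, beta ended with 27.5 % as target and zeta delivered 21.7 %. Beta was also left for 150 h, where the factor 1.91 gives 65.6 %, and that run read 65.6 %.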